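The dusk run shows how fast substrate goes when reagent is scarce, and that speed is what separates the new flasks.

| flask | substrate | reagent | remark | time |
|---|---|---|---|---|
| dusk | 0.31 M | 0.403 M | run made earlier |  |
| midnight | 0.31 M | 0.56 M | run made earlier |  |
| dawn | 0.31 M | 0.89 M | run made earlier |  |
| amber | 0.31 M | 0.403 M | everything together at the start | 4.0 h |
| violet | 0.31 M (fed, over 3.0 h) | 0.403 M | all else is in the flask from the start; the feed brings no volume worth counting | 4.0 h |
| green | 0.31 M (in portions, 2, over 3.0 h) | 0.403 M | first portion at the start, last at 3.0 h | 4.0 h |
| teal | 0.31 M | 0.403 M (fed, over 3.0 h) | all else is in the flask from the start; the feed brings no volume worth counting | 4.0 h |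

| run | time / h | target / % | substrate / % |
|---|---|---|---|
| dusk | 0.333 | 64.5 | 26.3 |
| dusk | 0.667 | 80.5 | 12.4 |
| dusk | 1.50 | 90.3 | 3.1 |
| dusk | 4.00 | 84.5 | 0.5 |
| midnight | 0.200 | 57.7 | 27.7 |
| midnight | 0.417 | 80.2 | 12.0 |
| midnight | 1.00 | 93.2 | 1.7 |
| midnight | 2.50 | 89.0 | 0 |
| dawn | 0.200 | 69.6 | 15.2 |
| dawn | 0.417 | 90.3 | 4.1 |
| dawn | 1.00 | 95.7 | 0 |
| dawn | 2.50 | 89.5 | 0.3 |

(each reading ± 0.5 percentage points)

- the best flask by amount of target, in percent of the substrate charged; "all alike" if 1.5 percentage points covers them all (amber / violet / green / teal / all alike)
- amount of target at the end, in percent of the substrate charged, amber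
- amount of target at the end, in percent of the substrate charged, violet
- amount of target at the end, in percent of the substrate charged, green
- amount of target at the end, in percent of the substrate charged, teal

1. In the dusk run substrate fell from 26.3% to 12.4% between 0.333 h and 0.667 h. Reagent, taken as its charge minus the substrate gone, stood near 0.153 M. We treat substrate as pseudo-first-order, losing a share k[R] per hour, where [R] is the reagent concentration. This reads k = 14.7 L mol⁻¹ h⁻¹.

2. Objection: the dawn run reads 9.90 L mol⁻¹ h⁻¹, less than dusk, so the order in reagent is below one at high reagent. Our flasks carry the dusk charge, so we keep the dusk k.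

3. Call waiting time, W, the area under the substrate curve divided by the charge: for teal 1.15 h. That is half the time the feed needs to bring reagent equal to the substrate charge, if substrate falls in a straight line.

4. Objection: is reagent used as it arrives? With substrate at half its charge, reagent lives 0.438 h, shorter than the feed. So the straight line stands.

5. For dusk, summing the lifetimes 1/(k[R]) as reagent falls gives a rough estimate, W = 0.321 h. We expect violet, with reagent in excess during its feed, to wait no longer. By these estimates teal's substrate waits longer than dusk's, so a slow loss from substrate, if there is one, should weigh more in teal than in dusk. We therefore put teal below violet.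

6. The forecast gives amber 84.6%, violet 87.8%, green 84.2% and teal 86.8%, with violet best. Its ground: “Feeding delays formation, so target spends less time decaying”.

    substrate + reagent ⇌ adduct, settled at all times (K = 1.50 L mol⁻¹)
    adduct → target (k = 12.3 h⁻¹)
    target ⇌ isomer of the product (K = 0.630, k = 0.0446 h⁻¹)
    substrate ⇌ dormant form (K = 3.10, k = 0.114 h⁻¹)

The flasks give amber 84.3%, violet 87.2%, green 84.4% and teal 77.5%, so violet is best, and teal stands 9.3 percentage points under the forecast. At 3.00 h teal holds 13.8% as dormant form. The forward constant 0.114 h⁻¹ times our W for teal gives 13.1%. In violet, mean substrate of 0.0197 M over the first 3.0 h makes W 0.190 h, which gives 2.17%, and violet holds 2.08% as dormant form at 3.00 h.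

Readings and results were generated by integration on assumed constants, and the scatter is random.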